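**Retrosynthetic overview**
- The target is reached by desilylation of its bis-silyl ether. Ring A (C1–C2–C3–C4–C5–C10) is closed last, by forming C1–C2 in a strain-release homoaldol: a cyclopropanol on C4 (carbons C2, C3, C4) opens to the β-metallo ketone, which adds to the C1 aldehyde on C10.
- Enabling feature: the γ-hydroxy ketone of ring A, i.e. the 1,4 relation C1(OH)/C4(=O) with C2–C3 between them, on a ring B whose C10 and C5 already carry the C1 and C4 carbons trans-diequatorial.
- The C1 aldehyde and the C4 cyclopropanol (Kulinkovich on the C4 ester) are stored together as a trans-fused cyclic methyl acetal, a temporary ring, while ring B is dressed: C8–OH (OsO4 on the silyl enol ether), C7 acetyl (carbonylative Stille), C6–OH (conjugate borylation), acrylate (triflate carbonylation), C8 ester (Steglich).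
- Ring B comes from an enantioselective Diels–Alder reaction of a 2-silyloxybutadiene with ethyl (E)-3-methyl-4-oxobut-2-enoate, which sets quaternary C10 and C5 trans.
- Order of ring formation: ring B (step 2), then ring A (step 18); the acetal ring made in step 4 is opened again in step 17.

Key step: step 18

Locants are those of the eudesmane skeleton of the target: ring A = C1 (CHOH), C2, C3, C4 (C=O), C5, C10; ring B = C5, C6 (CHOH), C7, C8 (CH–O–acyl), C9, C10 (C–CH3); C11–C13 = methyl acrylate on C7; α = face opposite to the C10 methyl. The target is 1β-OH, 5α-H, 6α-OH, 7α-H, 8α-O-acyl, 10β-CH3.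

Assumption: the (S)-oxazaborolidinium catalyst of step 2 gives the (1R,6R) adduct; if the sense of induction is the opposite, the (R)-catalyst is used.

Step 1
Reactants: 1 but-3-en-2-one
Product: 2 2-(triisopropylsilyloxy)buta-1,3-diene
Conditions: iPr3SiOTf, Et3N, Et2O, 0 °C → rt
Reagents that add atoms: triisopropylsilyl trifluoromethanesulfonate, CC(C)[Si](OS(=O)(=O)C(F)(F)F)(C(C)C)C(C)C
Why: Soft enolisation and O-silylation of the methyl ketone (silyl enol ether formation) should give the 2-silyloxydiene; no stereocentre is formed.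

Step 2
Reactants: 2 2-(triisopropylsilyloxy)buta-1,3-diene; 3 ethyl (E)-3-methyl-4-oxobut-2-enoate
Product: 4 ethyl (1R,6R)-6-formyl-6-methyl-3-(triisopropylsilyloxy)cyclohex-3-ene-1-carboxylate
Conditions: (S)-1-(2-methylphenyl)-3,3-diphenyltetrahydro-1H,3H-pyrrolo[1,2-c][1,3,2]oxazaborole (20 mol %), HN(SO2CF3)2 (16 mol %), CH2Cl2, −78 → −40 °C
Reagents that add atoms: none
Why: Enantioselective Diels–Alder reaction under chiral oxazaborolidinium catalysis: the activated formyl group directs the nucleophilic CH2 terminus of the diene to the β-carbon (formyl-bearing C10 para to the silyloxy carbon C7), suprafacial addition to the E-alkene places the future C1 and C4 carbons trans on C10/C5, and the catalyst face sets both centres R.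

Step 3
Reactants: 4 ethyl (1R,6R)-6-formyl-6-methyl-3-(triisopropylsilyloxy)cyclohex-3-ene-1-carboxylate
Product: 5 ethyl (1R,6R)-6-(dimethoxymethyl)-6-methyl-3-(triisopropylsilyloxy)cyclohex-3-ene-1-carboxylate
Conditions: HC(OMe)3, CeCl3·7H2O (10 mol %), MeOH, 0 °C → rt
Reagents that add atoms: trimethyl orthoformate, COC(OC)OC; methanol, CO
Why: Chemoselective, nearly neutral acetalisation of the aldehyde should leave the TIPS enol ether and the ester untouched.

Step 4
Reactants: 5 ethyl (1R,6R)-6-(dimethoxymethyl)-6-methyl-3-(triisopropylsilyloxy)cyclohex-3-ene-1-carboxylate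
Product: 7 trans-fused spiro-cyclopropyl cyclic methyl acetal (C1–O–C4) of the ring B silyl enol ether, via cyclopropanol dimethyl acetal 6 (not isolated)
Conditions: EtMgBr (3 equiv), Ti(OiPr)4 (0.3 equiv), THF, 0 °C → rt; NH4Cl work-up; then PPTS (10 mol %), 4 Å sieves, CH2Cl2, rt
Reagents that add atoms: ethylmagnesium bromide, CC[Mg]Br
Why: Kulinkovich reaction (the titanacyclopropane from EtMgBr adds twice to the ester carbonyl and supplies C2 and C3) gives the cyclopropanol, whose hydroxyl then displaces one methoxy group by acid-catalysed transacetalisation; the five-membered acetal is trans-fused because C1 and C4 are trans-diequatorial, and its C1 forms as an anomer mixture that is erased in step 17.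

Step 5
Reactants: 7 trans-fused spiro-cyclopropyl cyclic methyl acetal of the ring B silyl enol ether
Product: 8 8α-hydroxy C7 ketone (cyclic acetal intact)
Conditions: OsO4 (2 mol %), N-methylmorpholine N-oxide, acetone/H2O, 0 °C → rt
Reagents that add atoms: osmium tetroxide, O=[Os](=O)(=O)=O (catalytic, reoxidised by N-methylmorpholine N-oxide, C[N+]1([O-])CCOCC1)
Why: Osmium-catalysed hydroxylation of the silyl enol ether (Rubottom-type α-hydroxylation): the oxidant should add to C8 from the α face, anti to the axial C10 methyl that lies 1,3 to C8 in the trans-fused bicycle, and loss of silanol gives the C7 ketone.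

Step 6
Reactants: 8 8α-hydroxy C7 ketone
Product: 9 8α-triethylsilyloxy C7 ketone
Conditions: Et3SiCl, imidazole, DMF, 0 °C
Reagents that add atoms: chlorotriethylsilane, CC[Si](Cl)(CC)CC
Why: Standard silylation of the secondary alcohol with a group that can later be removed in the presence of a TBS ether.

Step 7
Reactants: 9 8α-triethylsilyloxy C7 ketone
Product: 10 C7 enol triflate (C6=C7) with 8α-OTES
Conditions: KN(SiMe3)2, THF, −78 °C; then PhNTf2, −78 → 0 °C
Reagents that add atoms: N-phenylbis(trifluoromethanesulfonimide), O=S(=O)(N(c1ccccc1)S(=O)(=O)C(F)(F)F)C(F)(F)F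
Why: Kinetic enolisation and O-triflation: the bulky amide base should remove a C6 methylene proton and not the hindered α-silyloxy C8–H, which fixes the C6=C7 enol triflate.

Step 8
Reactants: 10 C7 enol triflate
Product: 11 7-acetyl C6=C7 enone with 8α-OTES
Conditions: Pd(PPh3)4 (5 mol %), LiCl, CO (1 atm), Me4Sn, THF, 55 °C
Reagents that add atoms: carbon monoxide, [C-]#[O+]; tetramethylstannane, C[Sn](C)(C)C
Why: Carbonylative Stille coupling of the vinyl triflate with tetramethyltin installs C11 (from CO) and C13 (methyl) as the methyl enone; no stereocentre is touched.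

Step 9
Reactants: 11 7-acetyl C6=C7 enone
Product: 13 6α-hydroxy-7β-acetyl compound (7α-H; 8α-OTES), via C6 pinacol boronate 12 (not isolated)
Conditions: B2pin2, CuCl (5 mol %), bis[2-(diphenylphosphino)phenyl] ether (5 mol %), NaOtBu (10 mol %), MeOH (2 equiv), THF, rt; then H2O2, pH 7 phosphate buffer, 0 °C
Reagents that add atoms: bis(pinacolato)diboron, CC1(C)OB(OC1(C)C)B1OC(C)(C)C(C)(C)O1; hydrogen peroxide, OO
Why: Copper-catalysed conjugate borylation followed by stereoretentive C–B oxidation: the boryl group should add to C6 from the α face (anti to the axial C10 methyl and to the C5 substituent), and C7, epimerisable next to the ketone, settles with the acetyl group equatorial, trans to both oxygen-bearing neighbours.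

Step 10
Reactants: 13 6α-hydroxy-7β-acetyl compound
Product: 14 6α-tert-butyldimethylsilyloxy-7β-acetyl compound
Conditions: tBuMe2SiOTf, 2,6-lutidine, CH2Cl2, −78 °C
Reagents that add atoms: tert-butyldimethylsilyl trifluoromethanesulfonate, CC(C)(C)[Si](C)(C)OS(=O)(=O)C(F)(F)F
Why: Silylation of the hindered β-hydroxy ketone under buffered, non-basic conditions avoids retro-aldol cleavage and β-elimination.

Step 11
Reactants: 14 6α-tert-butyldimethylsilyloxy-7β-acetyl compound
Product: 15 7β-[1-(trifluoromethanesulfonyloxy)vinyl] compound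
Conditions: KN(SiMe3)2, THF, −78 °C; then PhNTf2, −78 → 0 °C
Reagents that add atoms: N-phenylbis(trifluoromethanesulfonimide), O=S(=O)(N(c1ccccc1)S(=O)(=O)C(F)(F)F)C(F)(F)F
Why: Kinetic deprotonation of the methyl group of the methyl ketone (the tertiary C7–H is shielded by two silyloxy-bearing carbons) and O-triflation give the terminal enol triflate without epimerising C7.

Step 12
Reactants: 15 7β-[1-(trifluoromethanesulfonyloxy)vinyl] compound
Product: 16 7β-[1-(methoxycarbonyl)vinyl] compound (methyl acrylate C11–C13 complete)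
Conditions: Pd(OAc)2 (5 mol %), PPh3 (10 mol %), CO (1 atm), MeOH, Et3N, DMF, rt
Reagents that add atoms: carbon monoxide, [C-]#[O+]; methanol, CO
Why: Palladium-catalysed methoxycarbonylation of the vinyl triflate gives the 2-substituted methyl acrylate directly; C12 comes from CO.

Step 13
Reactants: 16 7β-[1-(methoxycarbonyl)vinyl] compound
Product: 17 8α-alcohol (6α-OTBS and cyclic acetal kept)
Conditions: HF·pyridine, pyridine, THF, 0 °C
Reagents that add atoms: none
Why: Selective desilylation: the secondary triethylsilyl ether should cleave much faster than the hindered secondary TBS ether under buffered fluoride.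

Step 14
Reactants: 18 ethyl 2-(hydroxymethyl)acrylate
Product: 19 ethyl 2-[(tert-butyldimethylsilyloxy)methyl]acrylate
Conditions: tBuMe2SiCl, imidazole, CH2Cl2, rt
Reagents that add atoms: tert-butylchlorodimethylsilane, CC(C)(C)[Si](C)(C)Cl
Why: Standard silylation of the primary allylic alcohol.

Step 15
Reactants: 19 ethyl 2-[(tert-butyldimethylsilyloxy)methyl]acrylate
Product: 20 2-[(tert-butyldimethylsilyloxy)methyl]acrylic acid
Conditions: LiOH, THF/H2O, 0 °C → rt; then 1 M HCl to pH 4
Reagents that add atoms: lithium hydroxide, [Li+].[OH-]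
Why: Saponification of the ethyl ester; the silyl ether survives brief aqueous base.

Step 16
Reactants: 17 8α-alcohol; 20 2-[(tert-butyldimethylsilyloxy)methyl]acrylic acid
Product: 21 8α-ester of 17 with acid 20
Conditions: EDC·HCl, DMAP (30 mol %), CH2Cl2, 0 °C → rt
Reagents that add atoms: none
Why: Steglich esterification of the only free hydroxyl, with retention at C8; fast acylation should outrun lactonisation of the C8 hydroxyl onto the C12 ester.

Step 17
Reactants: 21 8α-ester
Product: 22 lactol (hemiacetal between the C1 aldehyde and the C4 cyclopropanol oxygen)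
Conditions: PPTS (20 mol %), acetone/H2O 10:1, rt
Reagents that add atoms: water, O
Why: Mild acid hydrolysis of the cyclic methyl acetal through its oxocarbenium ion; both TBS ethers and both acrylates should survive.

Step 18
Reactants: 22 lactol
Product: 24 bis-TBS ether of the target (ring A closed; 1β-OH; C4 ketone), via open-chain cyclopropanol aldehyde 23 (not isolated)
Conditions: Et2Zn (3 equiv), 2,2′-bipyridine (30 mol %), THF/DMSO 5:1, 0 → 40 °C; then sat. aq. NH4Cl
Reagents that add atoms: none
Why: Proposed new method: Et2Zn deprotonates the lactol, ring–chain tautomerism gives the zinc cyclopropoxide and the C1 aldehyde (23), and strain-driven β-carbon scission of the cyclopropoxide gives the β-zincio ketone (zinc homoenolate of the C4 ketone), whose carbon C2 adds to the C1 aldehyde. The closest known reactions are the Et2Zn-mediated opening of cyclopropanols to zinc homoenolates with intermolecular trapping and the addition of zinc and titanium ester homoenolates to aldehydes; an intramolecular 1,2-addition of a ketone homoenolate to an aldehyde has not been shown. Ring A closes in the 6-exo-trig mode on the C1 carbonyl, through a chair fused to the all-equatorial chair of ring B. The only new stereocentre, C1, is set in that chair: the zinc-bound oxygen should take the equatorial site, free of 1,3-diaxial contacts with H3 and H5, which gives the 1β-alcohol, while C5 and C10 are already trans and are not touched. The step needs 1,2-addition through C2 to beat protonation of the homoenolate, the enolised-homoenolate pathway and aldol closure through C3. Intramolecularity (a six-membered ring, against a four-membered ring for attack through C4), aprotic conditions and the absence of any other aldehyde or ketone should secure this, and the two acrylates do not react with dialkylzincs without a copper or nickel catalyst.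

Step 19
Reactants: 24 bis-TBS ether of the target
Product: 25 target, methyl 1β,6α-dihydroxy-8α-[2-(hydroxymethyl)acryloyloxy]-4-oxo-15-nor-eudesm-11(13)-en-12-oate
Conditions: HF·pyridine, pyridine, THF, 0 °C → rt
Reagents that add atoms: none
Why: Fluoride-mediated cleavage of both TBS ethers under buffered, non-basic conditions avoids lactonisation, acyl migration and β-elimination of the β-hydroxy ketone.

**Compound list**
1 | but-3-en-2-one | CC(=O)C=C | starting material
2 | 2-(triisopropylsilyloxy)buta-1,3-diene | C=CC(=C)O[Si](C(C)C)(C(C)C)C(C)C | intermediate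
3 | ethyl (E)-3-methyl-4-oxobut-2-enoate | CCOC(=O)/C=C(C)/C=O | starting material
4 | ethyl (1R,6R)-6-formyl-6-methyl-3-(triisopropylsilyloxy)cyclohex-3-ene-1-carboxylate | C1[C@@](C)(C=O)[C@H](C(=O)OCC)CC(O[Si](C(C)C)(C(C)C)C(C)C)=C1 | intermediate
5 | ethyl (1R,6R)-6-(dimethoxymethyl)-6-methyl-3-(triisopropylsilyloxy)cyclohex-3-ene-1-carboxylate | C1[C@@](C)(C(OC)OC)[C@H](C(=O)OCC)CC(O[Si](C(C)C)(C(C)C)C(C)C)=C1 | intermediate
6 | 1-[(1R,6R)-6-(dimethoxymethyl)-6-methyl-3-(triisopropylsilyloxy)cyclohex-3-en-1-yl]cyclopropan-1-ol | C1[C@@](C)(C(OC)OC)[C@H](C2(O)CC2)CC(O[Si](C(C)C)(C(C)C)C(C)C)=C1 | intermediate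
7 | cyclic methyl acetal: C1 (CH–OMe, both anomers) bonded to C10 and, through the acetal oxygen, to C4 (spiro cyclopropane carbon on C5); ring B with C7(OTIPS)=C8; 5α-H, 10β-CH3 (trans-fused) | C1[C@@]2(C)C(OC)OC3(CC3)[C@@H]2CC(O[Si](C(C)C)(C(C)C)C(C)C)=C1 | intermediate
8 | as 7, ring B with C7 ketone and 8α-OH | O[C@H]1C[C@@]2(C)C(OC)OC3(CC3)[C@@H]2CC1=O | intermediate
9 | as 8, 8α-OSiEt3 | CC[Si](CC)(CC)O[C@H]1C[C@@]2(C)C(OC)OC3(CC3)[C@@H]2CC1=O | intermediate
10 | as 9, C7 enol triflate (C6=C7) | CC[Si](CC)(CC)O[C@H]1C[C@@]2(C)C(OC)OC3(CC3)[C@@H]2C=C1OS(=O)(=O)C(F)(F)F | intermediate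
11 | as 9, 7-acetyl C6=C7 enone | CC[Si](CC)(CC)O[C@H]1C[C@@]2(C)C(OC)OC3(CC3)[C@@H]2C=C1C(C)=O | intermediate
12 | 6α-(pinacolboryl)-7β-acetyl (7α-H), 8α-OSiEt3 | CC[Si](CC)(CC)O[C@H]1C[C@@]2(C)C(OC)OC3(CC3)[C@@H]2[C@@H](B4OC(C)(C)C(C)(C)O4)[C@@H]1C(C)=O | intermediate
13 | 6α-hydroxy-7β-acetyl, 8α-OSiEt3 | CC[Si](CC)(CC)O[C@H]1C[C@@]2(C)C(OC)OC3(CC3)[C@@H]2[C@@H](O)[C@@H]1C(C)=O | intermediate
14 | 6α-OTBS-7β-acetyl, 8α-OSiEt3 | CC[Si](CC)(CC)O[C@H]1C[C@@]2(C)C(OC)OC3(CC3)[C@@H]2[C@@H](O[Si](C)(C)C(C)(C)C)[C@@H]1C(C)=O | intermediate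
15 | as 14, 7β-[1-(triflyloxy)vinyl] | CC[Si](CC)(CC)O[C@H]1C[C@@]2(C)C(OC)OC3(CC3)[C@@H]2[C@@H](O[Si](C)(C)C(C)(C)C)[C@@H]1C(=C)OS(=O)(=O)C(F)(F)F | intermediate
16 | as 14, 7β-[1-(methoxycarbonyl)vinyl] | CC[Si](CC)(CC)O[C@H]1C[C@@]2(C)C(OC)OC3(CC3)[C@@H]2[C@@H](O[Si](C)(C)C(C)(C)C)[C@@H]1C(=C)C(=O)OC | intermediate
17 | as 16, 8α-OH | O[C@H]1C[C@@]2(C)C(OC)OC3(CC3)[C@@H]2[C@@H](O[Si](C)(C)C(C)(C)C)[C@@H]1C(=C)C(=O)OC | intermediate
18 | ethyl 2-(hydroxymethyl)acrylate | C=C(CO)C(=O)OCC | starting material
19 | ethyl 2-[(tert-butyldimethylsilyloxy)methyl]acrylate | C=C(CO[Si](C)(C)C(C)(C)C)C(=O)OCC | intermediate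
20 | 2-[(tert-butyldimethylsilyloxy)methyl]acrylic acid | C=C(CO[Si](C)(C)C(C)(C)C)C(=O)O | intermediate
21 | as 17, 8α-O-{2-[(TBS-oxy)methyl]acryloyl} | C=C(CO[Si](C)(C)C(C)(C)C)C(=O)O[C@H]1C[C@@]2(C)C(OC)OC3(CC3)[C@@H]2[C@@H](O[Si](C)(C)C(C)(C)C)[C@@H]1C(=C)C(=O)OC | intermediate
22 | lactol of 21 (C1 = CH–OH, both anomers) | C=C(CO[Si](C)(C)C(C)(C)C)C(=O)O[C@H]1C[C@@]2(C)C(O)OC3(CC3)[C@@H]2[C@@H](O[Si](C)(C)C(C)(C)C)[C@@H]1C(=C)C(=O)OC | intermediate
23 | open form of 22: C10 carries CH3 (β) and CHO (α), C5 carries 1-hydroxycyclopropyl (β) | C=C(CO[Si](C)(C)C(C)(C)C)C(=O)O[C@H]1C[C@@](C)(C=O)[C@H](C2(O)CC2)[C@@H](O[Si](C)(C)C(C)(C)C)[C@@H]1C(=C)C(=O)OC | intermediate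
24 | target with 6α-OTBS and CH2OTBS (1β-OH, 4-oxo, 5α-H) | C=C(CO[Si](C)(C)C(C)(C)C)C(=O)O[C@H]1C[C@@]2(C)[C@H](O)CCC(=O)[C@@H]2[C@@H](O[Si](C)(C)C(C)(C)C)[C@@H]1C(=C)C(=O)OC | intermediate
25 | methyl 1β,6α-dihydroxy-8α-[2-(hydroxymethyl)acryloyloxy]-4-oxo-15-nor-eudesm-11(13)-en-12-oate (5α-H, 7α-H, 10β-CH3) | C=C(CO)C(=O)O[C@H]1C[C@@]2(C)[C@H](O)CCC(=O)[C@@H]2[C@@H](O)[C@@H]1C(=C)C(=O)OC | target

**Step count**
Total step count: 19. Longest linear sequence: 17 steps (steps 1–13 and 16–19).

**Steps most likely to fail**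

1. Step 18 (Proposed new method). The ring-opened zinc homoenolate may be protonated or enolised (giving the ethyl ketone or aldol closure through C3) before C1–C2 bond formation, or the ring may close with poor facial selectivity at C1. The fallback uses known reactions and runs from 22 back to 24. Electrophilic ring opening of the cyclopropanol of 22 with N-iodosuccinimide (CH2Cl2, 0 °C) should give the β-iodoethyl ketone aldehyde F1. A cobalt-catalysed alkylchromium Barbier-type addition (CrCl2, cobalt phthalocyanine C32H16CoN8 as catalyst, DMF, rt), which is selective for aldehydes over ketones and esters, should then form the same C1–C2 bond and return 24.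

2. Step 2. The catalysed cycloaddition of this trisubstituted enal may be sluggish or may proceed with low enantio- or regiocontrol. The fallback replaces catalyst control by a separable, traceless auxiliary and runs from 3 back to 7. Transesterification of 3 with (1R,2S,5R)-menthol (Ti(OiPr)4 as catalyst, toluene, 80 °C) gives the menthyl ester F2. Its thermal Diels–Alder reaction with 2 (toluene, 80 °C), still aldehyde-directed and stereospecific for the trans relationship, gives the (1R,6R) adduct F3 and the (1S,6S) adduct F4, which are separated by chromatography or crystallisation. F3 is acetalised as in step 3 to the dimethyl acetal F5, and the Kulinkovich/transacetalisation sequence of step 4 expels the menthyl group and returns 7.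

3. Step 9. Boryl-copper addition to the hindered enone may be slow or face-unselective, or the C8 silyloxy group may undergo β-elimination from the copper enolate. The fallback runs from 11 back to 13. Nucleophilic epoxidation of 11 (tBuOOH, DBU, CH2Cl2) from the α face should give the 6α,7α-epoxy ketone F6. Reduction with sodium (phenylseleno)triethoxyborate (from PhSeSePh and NaBH4 in EtOH, AcOH buffer) cleaves the Cα–O bond and should return the β-hydroxy ketone 13 after equilibration at C7.

Further compounds
F1 | step 18 | β-iodoethyl ketone aldehyde (C5 carries C(=O)CH2CH2I, C10 carries CHO; otherwise as 23) | C=C(CO[Si](C)(C)C(C)(C)C)C(=O)O[C@H]1C[C@@](C)(C=O)[C@H](C(=O)CCI)[C@@H](O[Si](C)(C)C(C)(C)C)[C@@H]1C(=C)C(=O)OC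
F2 | step 2 | (1R,2S,5R)-menthyl (E)-3-methyl-4-oxobut-2-enoate | CC(C)[C@@H]1CC[C@@H](C)C[C@H]1OC(=O)/C=C(C)/C=O
F3 | step 2 | (1R,2S,5R)-menthyl (1R,6R)-6-formyl-6-methyl-3-(triisopropylsilyloxy)cyclohex-3-ene-1-carboxylate | C1[C@@](C)(C=O)[C@H](C(=O)O[C@@H]2C[C@H](C)CC[C@H]2C(C)C)CC(O[Si](C(C)C)(C(C)C)C(C)C)=C1
F4 | step 2 | (1R,2S,5R)-menthyl (1S,6S)-6-formyl-6-methyl-3-(triisopropylsilyloxy)cyclohex-3-ene-1-carboxylate | C1[C@](C)(C=O)[C@@H](C(=O)O[C@@H]2C[C@H](C)CC[C@H]2C(C)C)CC(O[Si](C(C)C)(C(C)C)C(C)C)=C1
F5 | step 2 | (1R,2S,5R)-menthyl (1R,6R)-6-(dimethoxymethyl)-6-methyl-3-(triisopropylsilyloxy)cyclohex-3-ene-1-carboxylate | C1[C@@](C)(C(OC)OC)[C@H](C(=O)O[C@@H]2C[C@H](C)CC[C@H]2C(C)C)CC(O[Si](C(C)C)(C(C)C)C(C)C)=C1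
F6 | step 9 | 6α,7α-epoxy-7-acetyl compound (8α-OSiEt3, cyclic acetal as in 11) | CC[Si](CC)(CC)O[C@H]1C[C@@]2(C)C(OC)OC3(CC3)[C@@H]2[C@H]4O[C@@]14C(C)=O
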